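## Retrosynthetic overview

1. The last C–C bond (C8–Cα) is cut by a Stille disconnection into an (E)-vinylstannane carrying the finished 3,5,6-triol ring and a (Z)-3-bromo-5-ylidenebutenolide carrying the C23 polyenyne.
2. The butenolide is the only ring that is built. It is opened at the lactone O1–C5 bond to a (2E)-2-bromo-en-4-ynoic acid (terminal polyenyne + (E)-2,3-dibromoacrylic acid, then 5-exo-dig C–O closure), after the chain is complete and before the final coupling.
3. The stereochemical key step makes two C–O bonds: the triol comes from (R)-4-ethynyl-3,5,5-trimethylcyclohex-3-en-1-ol by a new hydroxyl-directed one-pot anti-dihydroxylation (O at C6 syn, O at C5 anti to the C3–OH).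
4. The polyenyne comes from a Wittig union of a C15 acetylenic tributylphosphonium salt with a C8 dienynal.
5. Both carbocycles are bought as (4R,6R)-actinol and pass through one hydroxy enol triflate (Sonogashira with TMS-acetylene or with (E)-3-methylpent-2-en-4-yn-1-ol).

Assumption: (4R,6R)-actinol and (E)-3-methylpent-2-en-4-yn-1-ol are bought (industrial carotenoid/vitamin A building blocks); every step that handles a polyene is run under argon in the dark.

## Route

Step 1
Reactants: 1 (4R,6R)-4-hydroxy-2,2,6-trimethylcyclohexan-1-one (actinol; OH and 6-Me trans)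
Product: 4 (R)-4-hydroxy-2,6,6-trimethylcyclohex-1-en-1-yl trifluoromethanesulfonate, via TMS ether 2 (not isolated), via silyl enol triflate 3 (not isolated)
Conditions: LiHMDS (1.0 equiv), TMSCl (1.0 equiv), THF, −78 → 0 °C; LDA (1.2 equiv), −78 °C; PhNTf2 (1.2 equiv), −78 °C → rt; 1 M HCl, THF, 0 °C
Reagents that add atoms: N-phenylbis(trifluoromethanesulfonimide), O=S(=O)(N(c1ccccc1)S(=O)(=O)C(F)(F)F)C(F)(F)F; chlorotrimethylsilane, C[Si](C)(C)Cl (its atoms stay only in 2 and 3)
Why: Transient O-silylation masks the alcohol, the only enolisable α-position (C6–H) is deprotonated and the enolate is O-triflated (enolate triflation), and mild acid removes the TMS ether; the C6 stereocentre is erased on purpose and C4 (R) is untouched.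

Step 2
Reactants: 4 (R)-4-hydroxy-2,6,6-trimethylcyclohex-1-en-1-yl trifluoromethanesulfonate; 5 ethynyltrimethylsilane
Product: 7 (R)-4-ethynyl-3,5,5-trimethylcyclohex-3-en-1-ol, via TMS-enyne 6 (not isolated)
Conditions: Pd(PPh3)4 (5 mol %), CuI (10 mol %), i-Pr2NH, DMF, 50 °C; then K2CO3 (0.2 equiv), MeOH, rt
Reagents that add atoms: none
Why: Sonogashira coupling of the enol triflate followed by in situ methanolytic C-desilylation; the free hydroxyl is tolerated and no stereocentre is touched.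

Step 3
Reactants: 7 (R)-4-ethynyl-3,5,5-trimethylcyclohex-3-en-1-ol
Product: 9 (1S,2R,4S)-1-ethynyl-2,6,6-trimethylcyclohexane-1,2,4-triol, via cis-epoxy alcohol 8 (not isolated)
Conditions: H2WO4 (5 mol %), 30% aq H2O2 (1.5 equiv), t-BuOH/H2O 2:1 (unbuffered, pH ≈ 2), 40 °C; Na2S2O3 quench
Reagents that add atoms: hydrogen peroxide, OO; water, O
Why: Proposed new method: hydroxyl-directed tungsten-peroxo anti-dihydroxylation — the C3–OH binds the peroxotungstate as a tungstate ester and delivers O to the syn face of the tetrasubstituted C5=C6 bond (giving 8), and the same acidic tungstate then activates the oxirane so that water opens it trans-diaxially at C5 with inversion, because C6 is shielded by the gem-dimethyl group and its cationic character is disfavoured by the α-ethynyl group; this leaves C6–OH syn and C5–OH anti to C3–OH, and the closest known reactions are the tungstic acid/H2O2 trans-hydroxylation of simple alkenes and the V/W-catalysed hydroxyl-directed epoxidation of cyclohex-3-enols, which have not been combined as a directed anti-dihydroxylation of a homoallylic enyne.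

Step 4
Reactants: 9 (1S,2R,4S)-1-ethynyl-2,6,6-trimethylcyclohexane-1,2,4-triol
Product: 10 (1R,2R,4S)-2,6,6-trimethyl-1-[(E)-2-(tributylstannyl)ethenyl]cyclohexane-1,2,4-triol
Conditions: Bu3SnH (1.2 equiv), PdCl2(PPh3)2 (2 mol %), THF, 0 °C → rt
Reagents that add atoms: tributyltin hydride, CCCC[SnH](CCCC)CCCC
Why: Pd-catalysed syn-hydrostannation puts tin on the terminal carbon because the internal carbon is flanked by a fully substituted carbinol centre, and the syn addition fixes the E-alkene; the ring stereocentres are not involved.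

Step 5
Reactants: 4 (R)-4-hydroxy-2,6,6-trimethylcyclohex-1-en-1-yl trifluoromethanesulfonate; 11 (E)-3-methylpent-2-en-4-yn-1-ol
Product: 12 (R)-4-[(E)-5-hydroxy-3-methylpent-3-en-1-yn-1-yl]-3,5,5-trimethylcyclohex-3-en-1-ol
Conditions: Pd(PPh3)4 (5 mol %), CuI (10 mol %), i-Pr2NH, DMF, rt → 50 °C
Reagents that add atoms: none
Why: Sonogashira coupling of the enol triflate with the terminal alkyne; the E-enyne geometry of 11 is carried over unchanged.

Step 6
Reactants: 12 (R)-4-[(E)-5-hydroxy-3-methylpent-3-en-1-yn-1-yl]-3,5,5-trimethylcyclohex-3-en-1-ol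
Product: 14 tributyl{(E)-5-[(R)-4-hydroxy-2,6,6-trimethylcyclohex-1-en-1-yl]-3-methylpent-2-en-4-yn-1-yl}phosphonium bromide, via allylic bromide 13 (not isolated)
Conditions: NBS (1.05 equiv), Me2S (1.2 equiv), CH2Cl2, −20 → 0 °C; then PBu3 (1.2 equiv), 0 °C → rt
Reagents that add atoms: N-bromosuccinimide, O=C1CCC(=O)N1Br; tributylphosphine, CCCCP(CCCC)CCCC
Why: Corey–Kim bromination converts only the primary allylic alcohol (the secondary alkoxysulfonium salt does not ionise and returns the alcohol), and the bromide then quaternises PBu3 by SN2 without touching the alkene geometry.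

Step 7
Reactants: 11 (E)-3-methylpent-2-en-4-yn-1-ol; 15 (triphenylphosphoranylidene)acetaldehyde
Product: 17 (2E,4E)-5-methylhepta-2,4-dien-6-ynal, via enynal 16 (not isolated)
Conditions: MnO2 (10 equiv), toluene, rt; filter; then 15 (1.05 equiv), 70 °C
Reagents that add atoms: none
Why: MnO2 oxidises the allylic alcohol to the volatile enynal, which is homologated by two carbons in solution by an E-selective Wittig reaction with the stabilised formyl ylide.

Step 8
Reactants: 14 tributyl{(E)-5-[(R)-4-hydroxy-2,6,6-trimethylcyclohex-1-en-1-yl]-3-methylpent-2-en-4-yn-1-yl}phosphonium bromide; 17 (2E,4E)-5-methylhepta-2,4-dien-6-ynal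
Product: 18 (R)-4-[(3E,5E,7E,9E)-3,10-dimethyldodeca-3,5,7,9-tetraene-1,11-diyn-1-yl]-3,5,5-trimethylcyclohex-3-en-1-ol
Conditions: NaOMe (2.2 equiv), CH2Cl2/MeOH, 0 °C → rt, dark
Reagents that add atoms: none
Why: Wittig olefination with an allylic trialkylphosphonium ylide, a ylide class that gives the new disubstituted double bond E; the mild alkoxide base leaves the terminal alkyne, the free hydroxyl and the two E-enyne units alone.

Step 9
Reactants: 19 propiolic acid
Product: 20 (E)-2,3-dibromoprop-2-enoic acid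
Conditions: Br2 (1.0 equiv), CHCl3, 0 °C → rt, dark; recrystallise
Reagents that add atoms: bromine, BrBr
Why: Anti addition of bromine across the alkyne gives the E-dibromide, in which the β-bromine is cis to the carboxyl group as the later ring closure requires.

Step 10
Reactants: 18 (R)-4-[(3E,5E,7E,9E)-3,10-dimethyldodeca-3,5,7,9-tetraene-1,11-diyn-1-yl]-3,5,5-trimethylcyclohex-3-en-1-ol; 20 (E)-2,3-dibromoprop-2-enoic acid
Product: 22 (Z)-3-bromo-5-[(2E,4E,6E,8E)-11-((R)-4-hydroxy-2,6,6-trimethylcyclohex-1-en-1-yl)-2,9-dimethylundeca-2,4,6,8-tetraen-10-yn-1-ylidene]furan-2(5H)-one, via seco acid 21 (not isolated)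
Conditions: PdCl2(PPh3)2 (5 mol %), CuI (10 mol %), Et3N (4 equiv), MeCN, rt, dark
Reagents that add atoms: none
Why: Tandem Sonogashira coupling–lactonisation: oxidative addition is faster at the β-C–Br (cis to the carboxylate) than at the α-C–Br, and the (2E)-en-4-ynoate 21 closes by Cu/Pd-promoted 5-exo-dig anti-oxymetalation and protonolysis, so the new O1–C5 bond forms the butenolide and the anti addition fixes the Z exocyclic double bond.

Step 11
Reactants: 22 (Z)-3-bromo-5-ylidenebutenolide as named in step 10; 10 (1R,2R,4S)-2,6,6-trimethyl-1-[(E)-2-(tributylstannyl)ethenyl]cyclohexane-1,2,4-triol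
Product: 23 (Z)-5-[(2E,4E,6E,8E)-11-((R)-4-hydroxy-2,6,6-trimethylcyclohex-1-en-1-yl)-2,9-dimethylundeca-2,4,6,8-tetraen-10-yn-1-ylidene]-3-[(E)-2-((1R,2R,4S)-1,2,4-trihydroxy-2,6,6-trimethylcyclohexyl)ethenyl]furan-2(5H)-one (target)
Conditions: Pd2(dba)3 (5 mol %), AsPh3 (20 mol %), NMP, rt → 40 °C, dark
Reagents that add atoms: none
Why: Stille coupling at the α-bromobutenolide with retention of the E-vinylstannane geometry, under neutral conditions that leave the lactone, the four free hydroxyl groups and the polyenyne untouched.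

## Compound list

1 | (4R,6R)-4-hydroxy-2,2,6-trimethylcyclohexan-1-one (actinol) | CC1(C)C[C@H](O)C[C@@H](C)C1=O | starting material
2 | (4R,6R)-2,2,6-trimethyl-4-(trimethylsilyloxy)cyclohexan-1-one | CC1(C)C[C@H](O[Si](C)(C)C)C[C@@H](C)C1=O | intermediate
3 | (R)-2,6,6-trimethyl-4-(trimethylsilyloxy)cyclohex-1-en-1-yl trifluoromethanesulfonate | CC1=C(OS(=O)(=O)C(F)(F)F)C(C)(C)C[C@H](O[Si](C)(C)C)C1 | intermediate
4 | (R)-4-hydroxy-2,6,6-trimethylcyclohex-1-en-1-yl trifluoromethanesulfonate | CC1=C(OS(=O)(=O)C(F)(F)F)C(C)(C)C[C@H](O)C1 | intermediate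
5 | ethynyltrimethylsilane | C#C[Si](C)(C)C | starting material
6 | (R)-3,5,5-trimethyl-4-[(trimethylsilyl)ethynyl]cyclohex-3-en-1-ol | CC1=C(C#C[Si](C)(C)C)C(C)(C)C[C@H](O)C1 | intermediate
7 | (R)-4-ethynyl-3,5,5-trimethylcyclohex-3-en-1-ol | CC1=C(C#C)C(C)(C)C[C@H](O)C1 | intermediate
8 | (1S,3S,6S)-6-ethynyl-1,5,5-trimethyl-7-oxabicyclo[4.1.0]heptan-3-ol (epoxide cis to OH) | C#C[C@@]12C(C)(C)C[C@H](O)C[C@]1(C)O2 | intermediate
9 | (1S,2R,4S)-1-ethynyl-2,6,6-trimethylcyclohexane-1,2,4-triol | C#C[C@@]1(O)C(C)(C)C[C@H](O)C[C@@]1(C)O | intermediate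
10 | (1R,2R,4S)-2,6,6-trimethyl-1-[(E)-2-(tributylstannyl)ethenyl]cyclohexane-1,2,4-triol | CCCC[Sn](CCCC)(CCCC)/C=C/[C@@]1(O)C(C)(C)C[C@H](O)C[C@@]1(C)O | intermediate
11 | (E)-3-methylpent-2-en-4-yn-1-ol | C#C/C(C)=C/CO | starting material
12 | (R)-4-[(E)-5-hydroxy-3-methylpent-3-en-1-yn-1-yl]-3,5,5-trimethylcyclohex-3-en-1-ol | CC1=C(C#C/C(C)=C/CO)C(C)(C)C[C@H](O)C1 | intermediate
13 | (R)-4-[(E)-5-bromo-3-methylpent-3-en-1-yn-1-yl]-3,5,5-trimethylcyclohex-3-en-1-ol | CC1=C(C#C/C(C)=C/CBr)C(C)(C)C[C@H](O)C1 | intermediate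
14 | tributyl{(E)-5-[(R)-4-hydroxy-2,6,6-trimethylcyclohex-1-en-1-yl]-3-methylpent-2-en-4-yn-1-yl}phosphonium bromide | CC1=C(C#C/C(C)=C/C[P+](CCCC)(CCCC)CCCC)C(C)(C)C[C@H](O)C1.[Br-] | intermediate
15 | (triphenylphosphoranylidene)acetaldehyde | O=CC=P(c1ccccc1)(c1ccccc1)c1ccccc1 | starting material
16 | (E)-3-methylpent-2-en-4-ynal | C#C/C(C)=C/C=O | intermediate
17 | (2E,4E)-5-methylhepta-2,4-dien-6-ynal | C#C/C(C)=C/C=C/C=O | intermediate
18 | (R)-4-[(3E,5E,7E,9E)-3,10-dimethyldodeca-3,5,7,9-tetraene-1,11-diyn-1-yl]-3,5,5-trimethylcyclohex-3-en-1-ol | CC1=C(C#C/C(C)=C/C=C/C=C/C=C(C)/C#C)C(C)(C)C[C@H](O)C1 | intermediate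
19 | propiolic acid | C#CC(=O)O | starting material
20 | (E)-2,3-dibromoprop-2-enoic acid | OC(=O)/C(Br)=C\Br | intermediate
21 | (2E,6E,8E,10E,12E)-2-bromo-15-[(R)-4-hydroxy-2,6,6-trimethylcyclohex-1-en-1-yl]-6,13-dimethylpentadeca-2,6,8,10,12-pentaene-4,14-diynoic acid | CC1=C(C#C/C(C)=C/C=C/C=C/C=C(C)/C#C/C=C(Br)\C(=O)O)C(C)(C)C[C@H](O)C1 | intermediate
22 | (Z)-3-bromo-5-[(2E,4E,6E,8E)-11-((R)-4-hydroxy-2,6,6-trimethylcyclohex-1-en-1-yl)-2,9-dimethylundeca-2,4,6,8-tetraen-10-yn-1-ylidene]furan-2(5H)-one | CC1=C(C#C/C(C)=C/C=C/C=C/C=C(C)/C=C2C=C(Br)C(=O)O/2)C(C)(C)C[C@H](O)C1 | intermediate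
23 | CNP0163979.1: (Z)-5-[(2E,4E,6E,8E)-11-((R)-4-hydroxy-2,6,6-trimethylcyclohex-1-en-1-yl)-2,9-dimethylundeca-2,4,6,8-tetraen-10-yn-1-ylidene]-3-[(E)-2-((1R,2R,4S)-1,2,4-trihydroxy-2,6,6-trimethylcyclohexyl)ethenyl]furan-2(5H)-one | CC1=C(C#C/C(C)=C/C=C/C=C/C=C(C)/C=C2C=C(/C=C/[C@@]3(O)C(C)(C)C[C@H](O)C[C@@]3(C)O)C(=O)O/2)C(C)(C)C[C@H](O)C1 | target

## Step count and risks

Total step count: 11. Longest linear sequence: 6 steps (1 → 4 → 12 → 14 → 18 → 22 → 23, i.e. steps 1, 5, 6, 8, 10, 11).

The three steps most likely to fail: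

**Step 3 (the proposed new reaction).** The hydroxyl group may fail to direct the peroxotungstate, the epoxide may open at C6 or eliminate to an allylic alcohol, or the secondary alcohol may be over-oxidised. The fallback sets out from 7 and comes back at 9, and replaces the single-catalyst tandem by two separate established reactions. First, hydroxyl-directed vanadium epoxidation (VO(acac)2 2 mol %, t-BuOOH, CH2Cl2, rt) gives the cis-epoxy alcohol 8, which is now isolated and its configuration checked. Second, Brønsted-acid trans-diaxial hydrolysis (cat. HClO4, THF/H2O, 0 °C → rt) opens 8 at C5 to give 9. No compound outside the list is made.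

**Step 8 (Wittig union).** The allylic ylide can give some Z isomer at the new double bond and can scramble the neighbouring E-enyne, giving the 9Z-type isomer typical of acetylenic carotenoids. The fallback sets out from 12 and from the solution of 16 made as in step 7, and comes back at 18. It replaces the olefination by an sp2–sp2 coupling at the adjacent single bond, so every double bond comes from a stereodefined precursor.
- 12 is oxidised with MnO2 (allylic OH only) to (E)-5-[(R)-4-hydroxy-2,6,6-trimethylcyclohex-1-en-1-yl]-3-methylpent-2-en-4-ynal F1.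
- Takai iodo-olefination (CrCl2, CHI3, THF) converts it into (R)-4-[(3E,5E)-6-iodo-3-methylhexa-3,5-dien-1-yn-1-yl]-3,5,5-trimethylcyclohex-3-en-1-ol F2.
- 16 is converted by Takai–Utimoto borylation (CrCl2, LiI, Cl2CHBpin, THF) into 4,4,5,5-tetramethyl-2-[(1E,3E)-4-methylhexa-1,3-dien-5-yn-1-yl]-1,3,2-dioxaborolane F3.
- Copper-free Suzuki–Miyaura coupling of the two (Pd(PPh3)4, aq K3PO4, THF, rt) gives 18.

**Step 10 (tandem coupling–lactonisation).** Risks are 6-endo closure to a pyranone, a second coupling at the α-bromide, and alkyne homocoupling on a sensitive polyenyne. The fallback sets out from 18 and 20 and comes back at 22, and separates the C–C coupling from the C–O ring closure.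
- 20 is esterified (MeOH, cat. H2SO4) to methyl (E)-2,3-dibromoprop-2-enoate F4.
- β-Selective Sonogashira coupling with 18 (PdCl2(PPh3)2, CuI, Et3N, MeCN, rt) gives methyl (2E,6E,8E,10E,12E)-2-bromo-15-[(R)-4-hydroxy-2,6,6-trimethylcyclohex-1-en-1-yl]-6,13-dimethylpentadeca-2,6,8,10,12-pentaene-4,14-diynoate F5.
- LiOH (THF/H2O, 0 °C) gives the acid 21, now isolated.
- Silver(I)-catalysed 5-exo-dig lactonisation (AgNO3 10 mol %, acetone, rt, dark), which is Z-selective, closes 21 to 22.

## Further compounds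

F0 | step 3 | none | none
F1 | step 8 | (E)-5-[(R)-4-hydroxy-2,6,6-trimethylcyclohex-1-en-1-yl]-3-methylpent-2-en-4-ynal | CC1=C(C#C/C(C)=C/C=O)C(C)(C)C[C@H](O)C1
F2 | step 8 | (R)-4-[(3E,5E)-6-iodo-3-methylhexa-3,5-dien-1-yn-1-yl]-3,5,5-trimethylcyclohex-3-en-1-ol | CC1=C(C#C/C(C)=C/C=C/I)C(C)(C)C[C@H](O)C1
F3 | step 8 | 4,4,5,5-tetramethyl-2-[(1E,3E)-4-methylhexa-1,3-dien-5-yn-1-yl]-1,3,2-dioxaborolane | C#C/C(C)=C/C=C/B1OC(C)(C)C(C)(C)O1
F4 | step 10 | methyl (E)-2,3-dibromoprop-2-enoate | COC(=O)/C(Br)=C\Br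
F5 | step 10 | methyl (2E,6E,8E,10E,12E)-2-bromo-15-[(R)-4-hydroxy-2,6,6-trimethylcyclohex-1-en-1-yl]-6,13-dimethylpentadeca-2,6,8,10,12-pentaene-4,14-diynoate | CC1=C(C#C/C(C)=C/C=C/C=C/C=C(C)/C#C/C=C(Br)\C(=O)OC)C(C)(C)C[C@H](O)C1
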